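**Retrosynthetic overview**

1. 15 ⇐ 14 by Luche reduction of the C4 ketone; 14 ⇐ 11 by building the C3 methoxy enol ether next to the C4 ketone (α-hydroxylation, oxidation to the diosphenol, O-methylation).
2. 11 ⇐ 8 by an oxidative pinacol-type 1,2-shift of C6 from C4 to C5: the six-membered ring C1–C8–C5–C4–C6–C7 of a bicyclo[2.2.2]octene contracts to the cyclopentanone C1–C8–C5–C6–C7, and the menthyl auxiliary leaves.
3. 8 ⇐ diene 6 + (E)-methylisoeugenol 7 by a radical-cation [4+2] (bonds C1–C7 and C4–C6, both six-membered rings at once); 6 ⇐ cyclohexane-1,3-dione 1, (−)-menthol 2, allyl bromide 4.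
4. Enabling feature: C8(=O) sits between the bridgeheads C1 and C5 and C4 carries oxygen, so C4(O)–C5–C8(=O) on the ring C1–C8–C5–C6–C7 is the product pattern of a 1,2-shift to C5 pushed by an oxygen on C4; the endo aryl group of the [4+2] adduct becomes the 6-exo aryl group.
5. Ring order: cyclohexane ring of 1 → bicyclo[2.2.2]octene (step 4) → bicyclo[3.2.1]octane by ring contraction (step 5).

Key step: step 5

Remark on numbering: C1–C8 are the core atoms of 15 (C1 allyl bridgehead, C2=C3(OMe), C4 carbinol, C5 bridgehead H, C6 aryl, C7 methyl, C8 ketone) and are kept for every intermediate.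
Assumption: the menthyl ether of 6 is not relied on for facial control in step 4. The adduct is expected as two facial diastereomers with the same endo/trans arrangement and bicyclic cores of opposite configuration. They are separated by chromatography, and the configuration of 8 is assigned before step 5. If the other diastereomer predominates, (+)-menthol serves equally.
Assumption: 7 is used as the pure E isomer, since the trans C6/C7 relationship derives from it.

**Step 1**
Reactants: 1 cyclohexane-1,3-dione; 2 (−)-menthol
Product: 3 3-[(1R,2S,5R)-menthyloxy]cyclohex-2-en-1-one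
Conditions: p-TsOH·H2O (cat.), toluene, reflux, Dean–Stark trap
Reagents that add atoms: none
Why: Acid-catalysed enol etherification of a cyclic 1,3-dione with azeotropic removal of water gives the vinylogous ester and installs the chiral alkoxy group that is later lost in the key step.

**Step 2**
Reactants: 3 3-(menthyloxy)cyclohex-2-en-1-one; 4 allyl bromide
Product: 5 6-allyl-3-(menthyloxy)cyclohex-2-en-1-one (both epimers at the allyl-bearing carbon)
Conditions: LiN(iPr)2, THF, −78 °C; then 4, −78 to 0 °C
Reagents that add atoms: none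
Why: Stork–Danheiser alkylation: kinetic α′-deprotonation of the vinylogous ester and C-allylation at the future C1, whose configuration is erased in step 3.

**Step 3**
Reactants: 5 6-allyl-3-(menthyloxy)cyclohex-2-en-1-one
Product: 6 1-allyl-2-(tert-butyldimethylsilyloxy)-4-(menthyloxy)cyclohexa-1,3-diene
Conditions: LiN(iPr)2, THF, −78 °C; then TBSCl, DMPU, −78 °C to rt
Reagents that add atoms: tert-butyldimethylsilyl chloride, CC(C)(C)[Si](C)(C)Cl
Why: A second kinetic α′-deprotonation and O-silylation of the cross-conjugated enolate gives the 1-alkoxy-3-silyloxy diene C4=C5–C8=C1 with its nucleophilic terminus at C1.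

**Step 4**
Reactants: 6 silyloxy diene; 7 (E)-methylisoeugenol
Product: 8 endo-aryl bicyclo[2.2.2]oct-2-ene adduct (C5=C8 enol ether, aryl on C6 syn to it, methyl on C7 anti)
Conditions: Ru(bpz)3(PF6)2 (1 mol %), air, MeNO2, blue LEDs, rt, 6 in excess; chromatography on NEt3-deactivated SiO2
Reagents that add atoms: none
Why: Proposed new method: single-electron oxidation of 7 (or 6) should open a radical-cation [4+2] in which the nucleophilic diene terminus C1 bonds to the β-carbon C7 of the styrene (a union of two donor carbons) and the benzylic C6 then closes onto the alkoxy-bearing C4; the trans C6/C7 relationship comes from the E-alkene, the endo rule puts the aryl group syn to the new C5=C8 bridge, and the facial diastereomer formed alongside is removed by chromatography; closest known reaction type: photoredox or aminium-salt radical-cation Diels–Alder of anethole-type styrenes with cyclohexa-1,3-diene, not yet shown for a tetrasubstituted 1-alkoxy-3-silyloxy diene.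

**Step 5**
Reactants: 8 endo-aryl bicyclo[2.2.2]oct-2-ene adduct
Product: 11 1-allyl-6-exo-aryl-7-endo-methylbicyclo[3.2.1]octane-4,8-dione, via α-iodanyl ketone 9 (not isolated), via oxocarbenium tosylate 10 (not isolated)
Conditions: PhI(OH)OTs, 2,6-di-tert-butyl-4-methylpyridine, CH2Cl2/MeCN, −40 to 0 °C; then aq NaHCO3
Reagents that add atoms: water, O
Why: Proposed new method: the silyl enol ether of 8 should attack the trivalent iodine of PhI(OH)OTs through C5 on the face syn to the C2–C3 bridge (the other face is covered by the endo aryl group), unveiling the C8 ketone and giving α-iodanyl ketone 9; the C4–C6 bond lies anti to the C5–I bond and migrates to C5 as iodobenzene departs, the ether oxygen on C4 carrying the charge as oxocarbenium ion 10, which is hydrolysed on work-up to the C4 ketone with release of menthol. The closest known reaction types are the acid-induced pinacol-type rearrangement of 1-alkoxybicyclo[2.2.2]octan-2-yl derivatives to bicyclo[3.2.1]octan-2-ones and the α-functionalisation of silyl enol ethers by PhI(OH)OTs through α-iodanyl ketones. No ring is closed by a cyclisation: the cyclopentanone C1–C8–C5–C6–C7 arises by a 1,2-shift that contracts the six-membered ring C1–C8–C5–C4–C6–C7 and turns the bicyclo[2.2.2]octene into the bicyclo[3.2.1]octane. The new stereocentre C5 is fixed by the stereospecific course (C6 enters anti to iodine with retention at C6), so the endo aryl group of 8 becomes the 6-exo aryl group and the methyl group the 7-endo methyl group of 11. The step needs migration of C6 in preference to C3 and to capture of 9 by tosylate, by the ether oxygen or by the arene; the anti alignment of C4–C6, the higher migratory aptitude of the secondary benzylic C6 over the primary C3 and the oxygen push from C4 secure this.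

**Step 6**
Reactants: 11 bicyclo[3.2.1]octane-4,8-dione
Product: 12 3-hydroxy-4,8-dione (3-OH syn to C8 expected)
Conditions: LiN(SiMe3)2, THF, −78 °C; then 2-(phenylsulfonyl)-3-phenyloxaziridine, −78 °C; aqueous work-up
Reagents that add atoms: 2-(phenylsulfonyl)-3-phenyloxaziridine, O=S(=O)(c1ccccc1)N1OC1c1ccccc1
Why: Only the C4 ketone can enolise (toward C3; C5 is a bridgehead and C8 has no enolisable α-hydrogen), and electrophilic enolate hydroxylation should occur from the face syn to C8, the C3 configuration being destroyed in step 7.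

**Step 7**
Reactants: 12 3-hydroxy-4,8-dione
Product: 13 diosphenol (3-hydroxy-2-ene-4,8-dione)
Conditions: Dess–Martin periodinane, CH2Cl2, 0 °C to rt
Reagents that add atoms: none
Why: Dess–Martin oxidation of the acyloin gives the 3,4-dicarbonyl compound, which is enolisable only toward C2 and is therefore expected as its diosphenol tautomer.

**Step 8**
Reactants: 13 diosphenol
Product: 14 3-methoxybicyclo[3.2.1]oct-2-ene-4,8-dione
Conditions: Me2SO4, K2CO3, acetone, rt
Reagents that add atoms: dimethyl sulfate, COS(=O)(=O)OC
Why: O-Methylation of the acidic diosphenol with a hard electrophile gives the 3-methoxy enone.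

**Step 9**
Reactants: 14 3-methoxy-2-ene-4,8-dione
Product: 15 target
Conditions: NaBH4, CeCl3·7H2O, MeOH, −78 °C
Reagents that add atoms: none
Why: Luche reduction should favour 1,2-reduction of the conjugated C4 ketone over the non-conjugated C8 ketone (flanked by the quaternary C1 and shielded by the 6-exo aryl group), with hydride delivered from the face syn to C8, away from the C6–C7 bridge, so that the 4-OH ends anti to C8 as in 15.

**Compound list**

1 | cyclohexane-1,3-dione | O=C1CCCC(=O)C1 | starting material
2 | (−)-menthol, (1R,2S,5R)-5-methyl-2-(propan-2-yl)cyclohexan-1-ol | C[C@@H]1CC[C@H]([C@@H](C1)O)C(C)C | starting material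
3 | 3-{[(1R,2S,5R)-5-methyl-2-(propan-2-yl)cyclohexyl]oxy}cyclohex-2-en-1-one | O=C1CCCC(O[C@@H]2C[C@H](C)CC[C@H]2C(C)C)=C1 | intermediate
4 | allyl bromide (3-bromoprop-1-ene) | C=CCBr | starting material
5 | 6-allyl-3-[(1R,2S,5R)-menthyloxy]cyclohex-2-en-1-one, both epimers at the allyl-bearing carbon | C=CCC1CCC(O[C@@H]2C[C@H](C)CC[C@H]2C(C)C)=CC1=O | intermediate
6 | 1-allyl-2-(tert-butyldimethylsilyloxy)-4-[(1R,2S,5R)-menthyloxy]cyclohexa-1,3-diene | C=CCC1=C(O[Si](C)(C)C(C)(C)C)C=C(O[C@@H]2C[C@H](C)CC[C@H]2C(C)C)CC1 | intermediate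
7 | (E)-methylisoeugenol, 1,2-dimethoxy-4-[(1E)-prop-1-en-1-yl]benzene | C/C=C/c1ccc(OC)c(OC)c1 | starting material
8 | bicyclo[2.2.2]oct-2-ene adduct: bridgeheads C1 (allyl) and C4 (O-menthyl), C5=C8 enol ether (OTBS on C8), C2–C3 ethano bridge, C6 (3,4-dimethoxyphenyl, syn to C5=C8, bonded to C4), C7 (methyl, syn to C2–C3, bonded to C1) | C=CC[C@@]12CC[C@@](O[C@@H]3C[C@H](C)CC[C@H]3C(C)C)(C=C1O[Si](C)(C)C(C)(C)C)[C@@H](c1ccc(OC)c(OC)c1)[C@@H]2C | intermediate
9 | α-iodanyl ketone: C8 ketone, phenyl(tosyloxy)iodanyl group on C5 syn to the C2–C3 bridge | C=CC[C@@]12CC[C@@](O[C@@H]3C[C@H](C)CC[C@H]3C(C)C)([C@@H](I(c3ccccc3)OS(=O)(=O)c3ccc(C)cc3)C1=O)[C@@H](c1ccc(OC)c(OC)c1)[C@@H]2C | intermediate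
10 | O-menthyl oxocarbenium tosylate of the rearranged bicyclo[3.2.1]octan-8-one (C4=O+ menthyl) | C=CC[C@@]12CCC(=[O+][C@@H]3C[C@H](C)CC[C@H]3C(C)C)[C@@H](C1=O)[C@@H](c1ccc(OC)c(OC)c1)[C@@H]2C.Cc1ccc(cc1)S(=O)(=O)[O-] | intermediate
11 | 1-allyl-6-exo-(3,4-dimethoxyphenyl)-7-endo-methylbicyclo[3.2.1]octane-4,8-dione | C=CC[C@@]12CCC(=O)[C@@H](C1=O)[C@@H](c1ccc(OC)c(OC)c1)[C@@H]2C | intermediate
12 | 3-hydroxy derivative of 11 (3-OH syn to C8) | C=CC[C@@]12C[C@@H](O)C(=O)[C@@H](C1=O)[C@@H](c1ccc(OC)c(OC)c1)[C@@H]2C | intermediate
13 | diosphenol: 1-allyl-6-exo-aryl-3-hydroxy-7-endo-methylbicyclo[3.2.1]oct-2-ene-4,8-dione | C=CC[C@@]12C=C(O)C(=O)[C@@H](C1=O)[C@@H](c1ccc(OC)c(OC)c1)[C@@H]2C | intermediate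
14 | 1-allyl-6-exo-aryl-3-methoxy-7-endo-methylbicyclo[3.2.1]oct-2-ene-4,8-dione | C=CC[C@@]12C=C(OC)C(=O)[C@@H](C1=O)[C@@H](c1ccc(OC)c(OC)c1)[C@@H]2C | intermediate
15 | (1R,4R,5S,6S,7S)-6-(3,4-dimethoxyphenyl)-4-hydroxy-3-methoxy-7-methyl-1-(prop-2-en-1-yl)bicyclo[3.2.1]oct-2-en-8-one | C=CC[C@@]12C=C(OC)[C@H](O)[C@@H](C1=O)[C@@H](c1ccc(OC)c(OC)c1)[C@@H]2C | target

**Step count and risks**

Total step count: 9. Longest linear sequence: 9 steps (from cyclohexane-1,3-dione 1).

Steps most likely to fail:

1. Step 4 (Proposed new method). It may fail through oxidative aromatisation or hydrolysis of the electron-rich diene, through [2+2] closure to a vinylcyclobutane, or through poor endo and facial selectivity. Fallback with known chemistry, from 6 back to 8: a thermal normal-electron-demand Diels–Alder reaction of 6 with (E)-N-(but-2-enoyloxy)phthalimide (toluene, 110 °C) should give the endo redox-active ester adduct F1. Here C1 bonds to the β-carbon, the carboxyl on C6 is syn to the C5=C8 bridge, the methyl on C7 is anti, and the menthyl diastereomers are separated. Decarboxylative coupling of F1 with (3,4-dimethoxyphenyl)zinc chloride, catalysed by NiCl2·glyme and 4,4′-di-tert-butyl-2,2′-bipyridine (THF/DMF, rt), should then place the aryl group on the secondary C6 radical from the face away from the neighbouring methyl group, returning to 8.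

2. Step 5 (Proposed new method). It may fail through oxidation of the dimethoxyarene or the terminal alkene by the iodine reagent, through capture of the iodane by tosylate, by the ether oxygen or by the arene instead of carbon migration, or through migration of C3. Fallback with known chemistry, from 8 back to 11: Rubottom oxidation of 8 (mCPBA, NaHCO3, CH2Cl2, −20 °C; then HF·pyridine) should give the α-hydroxy ketone F2 with the hydroxyl on C5 on the face away from the aryl bridge. Sulfonylation (Tf2O, 2,6-di-tert-butyl-4-methylpyridine, CH2Cl2, −78 °C) gives the triflate F3. Its ionisation in buffered (CF3)2CHOH at rt triggers the same pinacol-type 1,2-shift of C6, anti to the leaving group and assisted by the ether oxygen, and aqueous work-up returns to 11.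

3. Step 9. It may fail through loss of chemoselectivity, with the bridging C8 ketone reduced alongside the C4 ketone. Fallback, from 14 back to 15: both ketones are reduced (NaBH4 in excess, CeCl3·7H2O, MeOH, 0 °C to rt) to the diol F4. The less hindered C4 hydroxyl is silylated selectively (TBSCl, imidazole, DMF) to give the silyl ether F5. Dess–Martin oxidation of the remaining neopentyl C8 carbinol gives the silyloxy ketone F6. HF·pyridine buffered with pyridine (THF, 0 °C) removes the silyl group and returns to 15.

**Further compounds**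

F1 | step 4 | endo N-acyloxyphthalimide adduct: as 8 but with C(=O)O-phthalimido on C6 in place of the aryl group | C=CC[C@@]12CC[C@@](O[C@@H]3C[C@H](C)CC[C@H]3C(C)C)(C=C1O[Si](C)(C)C(C)(C)C)[C@@H](C(=O)ON1C(=O)c3ccccc3C1=O)[C@@H]2C
F2 | step 5 | α-hydroxy ketone: C8 ketone, 5-OH syn to the C2–C3 bridge, bicyclo[2.2.2]octane | C=CC[C@@]12CC[C@@](O[C@@H]3C[C@H](C)CC[C@H]3C(C)C)([C@@H](O)C1=O)[C@@H](c1ccc(OC)c(OC)c1)[C@@H]2C
F3 | step 5 | triflate of F2 | C=CC[C@@]12CC[C@@](O[C@@H]3C[C@H](C)CC[C@H]3C(C)C)([C@@H](OS(=O)(=O)C(F)(F)F)C1=O)[C@@H](c1ccc(OC)c(OC)c1)[C@@H]2C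
F4 | step 9 | 4,8-diol of 14 (C4 as in 15, C8 configuration not defined) | C=CC[C@@]12C=C(OC)[C@H](O)[C@@H](C1O)[C@@H](c1ccc(OC)c(OC)c1)[C@@H]2C
F5 | step 9 | 4-O-tert-butyldimethylsilyl ether of F4 | C=CC[C@@]12C=C(OC)[C@H](O[Si](C)(C)C(C)(C)C)[C@@H](C1O)[C@@H](c1ccc(OC)c(OC)c1)[C@@H]2C
F6 | step 9 | 4-O-tert-butyldimethylsilyl ether of 15 | C=CC[C@@]12C=C(OC)[C@H](O[Si](C)(C)C(C)(C)C)[C@@H](C1=O)[C@@H](c1ccc(OC)c(OC)c1)[C@@H]2C
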